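**Remark on the chemistry:** the precursor and product of the key step are kept as the 3,4'-diacetates with a free 5-hydroxyl, and both structures agree atom for atom with the target. One electronic point is put right: O7 and O1 are meta to O5 and cannot stabilise a C8 cation by resonance, so C8 selectivity is argued from the para preference of phenoxonium capture. The electrolysis is assumed to run in the anode compartment of a divided cell.

## Structural features

The target is a flavonol: a 4H-chromen-4-one in which benzenoid ring A is fused to pyranone ring C through the C4a–C8a bond, with a 4-hydroxy-3-methoxyphenyl ring B joined to C2 by a single bond. It has no stereocenter, and its only non-aromatic alkene, the trisubstituted prenyl double bond, has no geometry. Ring A is fully differentiated: a hydroxyl at C5 hydrogen-bonded to the C4 carbonyl, hydrogen at C6, a prenyl ether at O7 and a methyl ether at O8. Ring C carries the free 3-hydroxyl (an enol), and ring B carries one phenol and one methyl ether. The fragile parts are the aryl prenyl ether (cleaved by strong or Lewis acids, lost on hydrogenation over palladium, prone to Claisen shift on heating) and the electron-rich 3-hydroxypyranone with its 5,8-dioxygenated ring A, which autoxidises readily in base. The real difficulty is not the skeleton, which can be bought as a natural flavonol with ring B already correct, but the regiochemistry of ring A: oxygen at C8 and not C6, methyl on O8 only, prenyl on O7 only, and O3, O5 and O4' free at the end. The key step exploits the fact that C8 is the para carbon of the 5-phenol across ring A: two-electron oxidation of that phenol makes C8 electrophilic, methanol delivers oxygen and methyl together, and reduction of the resulting C8 ketal restores the 5-hydroxyl beside a C8 methoxy with no selective O-methylation. O7 and O1 sit on the carbons flanking C8 (C7 and C8a), so they make ring A electron-rich but do not direct the capture by resonance.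

## Logic of the disconnections

**9 back to 7.** The O3–H and O4'–H bonds of 9 are exchanged for O–acetyl bonds. The ring B phenol and the C3 enol are the most easily oxidised sites of a flavonol and must be masked while ring A is oxidised; acetyl is small, electron-withdrawing, and the one acyl group whose selective removal from O7 is established. There is no gain in skeleton, but the oxidation-level changes become possible on a robust compound. The forward deacylation must leave the prenyl and methyl ethers alone and must not expose the free flavonol to base and air together.

**7 back to 8.** A second C8–O(methyl) bond is written in, turning the aromatic 5-hydroxy-8-methoxy ring A of 7 into the 5-oxo-8,8-dimethoxy dienone of 8. The ketal is the stable resting state of a phenol oxidation in 6, and its two-electron reduction expels exactly one methoxy group. The gain is that the methyl on O8 never has to be placed selectively against O5, O3 and O4'. The forward reduction must outrun ketal hydrolysis and spare the allylic ether and both esters.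

**8 back to 5 and 6 (key disconnection).** Both C8–O bonds are cut and C8 returns to C–H. C8 is para to the 5-hydroxyl, so oxidation of that one phenol is enough to activate it. The gain is the largest of the route: the ring A problem collapses to a compound with the oxygenation pattern of a commercial flavonol. The forward step must oxidise ring A in preference to ring B, the C3 enol ester and the prenyl alkene, must capture 6 at C8 and not C6, and must keep both acetates intact in an alcoholic medium.

**5 back to 3 and 4.** The O7–CH2 bond of the prenyl ether is cut. O7 is the most acidic hydroxyl of the flavone and 4 is a commercial C5 alcohol, so the ether can be made by dehydrative coupling with no base present. The gain is removal of the only appendage absent from the natural flavonol. The forward step must alkylate O7 and not the chelated O5, avoid allylic transposition, and leave the two acetates where they are.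

**3 back to 2.** The O7–H bond is exchanged for an O7–acetyl bond. O7 cannot be addressed directly beside O3 and O4', but as acetates the three differ in leaving-group ability, and the 7-acetate, para to the C4 carbonyl, is the most labile. The gain is that differentiating four hydroxyls reduces to one acylation and one selective deacylation. The forward step must cleave one ester of three.

**2 back to 1.** Three O–acetyl bonds (O3, O7, O4') are cut, leading to the commercial flavonol 1, which already has ring B and the whole carbon skeleton. The forward acylation must stop before the hydrogen-bonded 5-hydroxyl reacts.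

## Other disconnections considered

**Alternative 1:** The cut is the C3–C4 bond of ring C. In the forward direction a triazolium-derived carbene with 1,8-diazabicycloundec-7-ene would couple the two aldehyde groups of the dialdehyde A2 in an intramolecular benzoin reaction, closing ring C as the racemic trans-dihydroflavonol A1.
- In its favour: every ring A oxygen, the C8 methoxy included, is fixed before the ring closes, so there is no C6-versus-C8 question; on regiochemical certainty this plan is better than the chosen one. Carbene-catalysed closure of 2-(2-oxoalkoxy)benzaldehydes to 3-hydroxychroman-4-ones is an established reaction class for ketone acceptors, so its mechanistic footing is also firmer than that of the anodic step.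
- Against it: both carbonyls of A2 are aldehydes, and the one that must become the acyl-anion equivalent is the hindered, electron-rich, di-ortho-substituted ring A aldehyde. The carbene should instead prefer the side-chain aldehyde, which carries an α-aryloxy group and would be expected to eliminate the ring A phenoxide by internal redox, or to enolise and self-condense.
- Endgame: A1 has two stereocenters that are made only to be destroyed by dehydrogenation to the flavonol. Its benzyl ethers can be removed only by hydrogenolysis or Lewis acid, neither compatible with a prenyl ether, so prenylation would follow deprotection and would need the same acetylation, thiolysis and Mitsunobu sequence used here.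
- Comparison: on structure the alternative builds what the chosen plan buys; on mechanism it is better precedented in class but worse matched to this substrate; on step economy it is clearly longer, since neither half of A2 is commercial. The two plans are equal in having no stereochemical issue in the final product.

**Alternative 2:** The cuts are C4a–C4 and C4–C3, with carbon monoxide A6 as C4. Zerovalent palladium formed from Pd(OAc)2 and Xantphos would insert into the aryl iodide A4, take up A6, and acylate the magnesium enolate (MgCl2, triethylamine) of the α-benzyloxy ketone A5 to give the 1,3-diketone A3; no ring closes in this step.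
- In its favour: it is a convergent three-component union, ring A regiochemistry is fixed in A4 (again better than the chosen plan), and the later acetal removal and cyclodehydration of a 2-oxygenated aryl 1,3-diketone to a flavone is classical chemistry, the equal of anything in the chosen route for reliability.
- Against it: the iodide of A4 sits between two ortho alkoxy groups on a tetra-oxygenated ring, so oxidative addition and acyl transfer would be slow, and direct non-carbonylative arylation or reduction could compete. Soft enolisation of a simple α-alkoxy aryl ketone is less favourable than for the malonate-type partners for which these conditions are usual, and O-acylation is possible.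
- Endgame: as in alternative 1, the benzyl ethers force prenylation to the end, after hydrogenolysis, with the same site-selection sequence.
- Comparison: structure and mechanism are sound and arguably safer at the key step, but the step count would be roughly twice that of the chosen plan because A4 needs a multi-step synthesis and the endgame repeats the protecting-group work.

**Alternative 3:** The cut is the O1–C8a bond. PhI(OAc)2 in methanol would oxidise the 2-hydroxy-5-methoxyphenyl ring of the diketone A8 to the quinone monoketal A9, whose future C8a is a doubly activated acceptor. The diketone enol oxygen would add there (6-endo oxa-Michael), and loss of methanol would re-aromatise ring A to the flavone dibenzoate A7.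
- In its favour: the oxidation acts on a 4-methoxyphenol, the ideal substrate for this reagent, so there is no doubt about which ring reacts, and O8 with its methyl is in place beforehand; on this point the alternative is better than the chosen plan. It is the equal of the chosen plan in carrying the prenyl ether through the key step, and A7 is the dibenzoate counterpart of 7, one deacylation from the target.
- Against it: A8 is a 2-hydroxyaryl 1,3-diketone and can close ring C the ordinary way, through its free phenol with loss of water. That facile pathway would place the methoxy group at C6 instead of C8 and would have to be suppressed throughout the preparation and oxidation of A8. Methanol competes with the enol oxygen for the acceptor carbon, and the 2-acyloxy-1,3-diketone is prone to acyl migration and retro-Claisen cleavage.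
- Comparison: the oxa-Michael and elimination sequence on a quinone monoketal is itself without direct precedent, so on mechanistic risk the two plans are about equal. On step economy the chosen plan is shorter, because A8 must be assembled from ring A and ring B building blocks by an acyl-transfer sequence.

Key step: step 4

## Route

Step 1
Reactants: 1 isorhamnetin [3,5,7-trihydroxy-2-(4-hydroxy-3-methoxyphenyl)-4H-chromen-4-one]
Product: 2 2-[4-(acetyloxy)-3-methoxyphenyl]-5-hydroxy-4-oxo-4H-chromene-3,7-diyl diacetate (3,7,4'-tri-O-acetylisorhamnetin)
Conditions: Ac2O (3.3 equiv), pyridine, CH2Cl2, 0 °C to rt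
Reagents that add atoms: acetic anhydride, CC(=O)OC(C)=O
Why: O-acylation of the three non-chelated hydroxyls; the 5-hydroxyl is held in a six-membered hydrogen bond to the C4 carbonyl and is acylated far more slowly, so a stoichiometric amount of anhydride without an acyl-transfer catalyst should stop at the triacetate.

Step 2
Reactants: 2 2-[4-(acetyloxy)-3-methoxyphenyl]-5-hydroxy-4-oxo-4H-chromene-3,7-diyl diacetate
Product: 3 2-[4-(acetyloxy)-3-methoxyphenyl]-5,7-dihydroxy-4-oxo-4H-chromen-3-yl acetate (3,4'-di-O-acetylisorhamnetin)
Conditions: PhSH (1.2 equiv), imidazole (0.3 equiv), N-methylpyrrolidone, 0 °C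
Reagents that add atoms: none
Why: Thiolysis (transacylation to thiophenol) removes the aryl acetate whose phenoxide is the best leaving group, the 7-acetate para to the C4 carbonyl; this selective 7-O-deacetylation is an established reaction of flavone acetates.

Step 3
Reactants: 3 2-[4-(acetyloxy)-3-methoxyphenyl]-5,7-dihydroxy-4-oxo-4H-chromen-3-yl acetate; 4 prenol (3-methylbut-2-en-1-ol)
Product: 5 2-[4-(acetyloxy)-3-methoxyphenyl]-5-hydroxy-7-[(3-methylbut-2-en-1-yl)oxy]-4-oxo-4H-chromen-3-yl acetate
Conditions: PPh3, diisopropyl azodicarboxylate, THF, 0 °C to rt
Reagents that add atoms: none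
Why: Mitsunobu etherification; the acidic 7-hydroxyl is the pronucleophile and attacks the primary carbon of the alkoxyphosphonium ion from 4 to give the linear prenyl ether, while the chelated 5-hydroxyl does not react and the neutral medium leaves both acetates in place.

Step 4
Reactants: 5 2-[4-(acetyloxy)-3-methoxyphenyl]-5-hydroxy-7-[(3-methylbut-2-en-1-yl)oxy]-4-oxo-4H-chromen-3-yl acetate; 6 methanol (two molecules; also the solvent)
Product: 8 2-[4-(acetyloxy)-3-methoxyphenyl]-8,8-dimethoxy-7-[(3-methylbut-2-en-1-yl)oxy]-4,5-dioxo-5,8-dihydro-4H-chromen-3-yl acetate, via 5-hydroxy-8-methoxyflavone diacetate 7 (not isolated)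
Conditions: graphite anode, Pt cathode, divided cell; anolyte LiClO4 (0.1 M), 2,6-lutidine (5 equiv), MeOH–CH2Cl2 (4:1), 0 °C; controlled anode potential, about 4 F/mol
Reagents that add atoms: none
Why: Proposed new method: at the carbon anode the hydrogen-bonded 5-phenol of 5 should lose two electrons and one proton (2,6-lutidine as acceptor) to give a ring A phenoxonium ion with positive charge at C6, C8 and C4a, and methanol 6 should add at the para carbon C8 and tautomerise to the 5-hydroxy-8-methoxy arene 7. As a 4-methoxyphenol, 7 is oxidised at a lower potential than 5, so it should be consumed at once by a second two-electron oxidation and a second methanol capture at C8, giving the cross-conjugated quinone monoketal 8, which has no phenol left and should resist further oxidation; four electrons pass per molecule and hydrogen is evolved at the cathode. The closest known reaction type is the anodic oxidation of phenols and 4-methoxyphenols in methanol to 4,4-dimethoxycyclohexa-2,5-dienones, and the same carbon of 5-hydroxyflavones is the one attacked in the Elbs persulfate oxidation; what has no precedent is the use of a chelated, meta-oxygenated flavone phenol. No ring closes and no stereocenter forms, since C8 ends with two identical methoxy groups. Ring A must be oxidised in preference to ring B and the enol, which the acetyl groups on O4' and O3 should ensure by raising the potential of both, and in preference to the trisubstituted prenyl alkene, which the controlled anode potential should ensure. Capture at C8 and not at C6 rests on the normal para preference of phenoxonium ions and on the greater stability of a para- over an ortho-quinone ketal; O7 and O1 are meta to O5 and give no resonance help, so this is the least secure point. The divided cell keeps cathodically formed methoxide from the acetates and keeps 8 from being reduced back, and the lutidine buffer shields the ketal and the prenyl ether from the acid released at the anode.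

Step 5
Reactants: 8 2-[4-(acetyloxy)-3-methoxyphenyl]-8,8-dimethoxy-7-[(3-methylbut-2-en-1-yl)oxy]-4,5-dioxo-5,8-dihydro-4H-chromen-3-yl acetate
Product: 7 2-[4-(acetyloxy)-3-methoxyphenyl]-5-hydroxy-8-methoxy-7-[(3-methylbut-2-en-1-yl)oxy]-4-oxo-4H-chromen-3-yl acetate
Conditions: Zn dust, AcOH (5 equiv), THF, 0 °C
Reagents that add atoms: none
Why: Reductive aromatisation of a quinone monoketal, an established route to 4-methoxyphenols: two-electron reduction of the dienone is followed by expulsion of one methoxide from C8, which restores aromatic ring A with the chelated 5-hydroxyl; the vinylic 3-acetate, the aryl acetate and the prenyl ether should not be reduced by zinc under these mild conditions.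

Step 6
Reactants: 7 2-[4-(acetyloxy)-3-methoxyphenyl]-5-hydroxy-8-methoxy-7-[(3-methylbut-2-en-1-yl)oxy]-4-oxo-4H-chromen-3-yl acetate
Product: 9 3,5-dihydroxy-2-(4-hydroxy-3-methoxyphenyl)-8-methoxy-7-[(3-methylbut-2-en-1-yl)oxy]-4H-chromen-4-one (target)
Conditions: NH3 (7 M in MeOH), THF, 0 °C to rt, under argon
Reagents that add atoms: none
Why: Ammonolysis of the enol acetate and the aryl acetate; the methyl and prenyl ethers are inert to ammonia, and exclusion of air should prevent autoxidation of the liberated flavonol.

## Compound list

1 | isorhamnetin, 3,5,7-trihydroxy-2-(4-hydroxy-3-methoxyphenyl)-4H-chromen-4-one | COc1cc(-c2oc3cc(O)cc(O)c3c(=O)c2O)ccc1O | starting material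
2 | 2-[4-(acetyloxy)-3-methoxyphenyl]-5-hydroxy-4-oxo-4H-chromene-3,7-diyl diacetate | COc1cc(-c2oc3cc(OC(C)=O)cc(O)c3c(=O)c2OC(C)=O)ccc1OC(C)=O | intermediate
3 | 2-[4-(acetyloxy)-3-methoxyphenyl]-5,7-dihydroxy-4-oxo-4H-chromen-3-yl acetate | COc1cc(-c2oc3cc(O)cc(O)c3c(=O)c2OC(C)=O)ccc1OC(C)=O | intermediate
4 | prenol, 3-methylbut-2-en-1-ol | CC(C)=CCO | starting material
5 | 2-[4-(acetyloxy)-3-methoxyphenyl]-5-hydroxy-7-[(3-methylbut-2-en-1-yl)oxy]-4-oxo-4H-chromen-3-yl acetate | COc1cc(-c2oc3cc(OCC=C(C)C)cc(O)c3c(=O)c2OC(C)=O)ccc1OC(C)=O | intermediate
6 | methanol | CO | starting material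
7 | 2-[4-(acetyloxy)-3-methoxyphenyl]-5-hydroxy-8-methoxy-7-[(3-methylbut-2-en-1-yl)oxy]-4-oxo-4H-chromen-3-yl acetate | COc1cc(-c2oc3c(OC)c(OCC=C(C)C)cc(O)c3c(=O)c2OC(C)=O)ccc1OC(C)=O | intermediate (transient in step 4, isolated in step 5)
8 | 2-[4-(acetyloxy)-3-methoxyphenyl]-8,8-dimethoxy-7-[(3-methylbut-2-en-1-yl)oxy]-4,5-dioxo-5,8-dihydro-4H-chromen-3-yl acetate | COc1cc(C2=C(OC(C)=O)C(=O)C3=C(O2)C(OC)(OC)C(OCC=C(C)C)=CC3=O)ccc1OC(C)=O | intermediate
9 | 3,5-dihydroxy-2-(4-hydroxy-3-methoxyphenyl)-8-methoxy-7-[(3-methylbut-2-en-1-yl)oxy]-4H-chromen-4-one | COc1cc(-c2oc3c(OC)c(OCC=C(C)C)cc(O)c3c(=O)c2O)ccc1O | target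

## Step count and least certain steps

Total step count: 6. Longest linear sequence: 6 steps (1 to 9).

**Step 4 (key step, proposed new method).**
- What may go wrong: electron transfer from the wrong part of the molecule (ring B or the prenyl alkene), or no clean oxidation at a usable potential because the hydrogen-bonded, meta-oxygenated 5-phenol is not ionised by lutidine. Further risks are capture of methanol at C6 instead of C8, methanolysis of an acetate followed by oxidation of the freed phenol or enol, and acid-catalysed exchange of the prenyloxy group for methoxy at the vinylogous ester stage.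
- Fallback (known chemistry, built on the Elbs persulfate oxidation): it sets out from 1 and returns to the route at 7.
  - 1 would be benzylated at O3, O7 and O4' (BnBr, K2CO3, DMF; the chelated 5-hydroxyl stays free) to 3,7-bis(benzyloxy)-2-[4-(benzyloxy)-3-methoxyphenyl]-5-hydroxy-4H-chromen-4-one F1.
  - Elbs oxidation (K2S2O8, aqueous KOH–pyridine, 10–20 °C), in which the 5-phenolate attacks the peroxide through its para carbon C8, should give the potassium 8-sulfate ester F2.
  - Hot dilute HCl with Na2SO3 would hydrolyse this to the 5,8-dihydroxyflavone F3.
  - Me2SO4 (1 equiv), K2CO3, acetone should methylate only the non-chelated 8-hydroxyl to give the 8-methyl ether F4.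
  - Hydrogenolysis (H2, Pd/C) would give limocitrin F5.
  - The logic of steps 1 to 3 is then repeated: Ac2O–pyridine to the 3,7,4'-triacetate F6, PhSH–imidazole to the 3,4'-diacetate F7, and Mitsunobu coupling with 4 to reach 7.
  - The detour takes eight operations to 7 instead of five, but every one is a reaction type established on flavonols.

**Step 5.**
- What may go wrong: hydrolysis of the ketal ahead of reduction, so that both methoxy groups are lost and ring A ends at the hydroquinone level; to a lesser extent, reductive cleavage of the allylic ether.
- Fallback from 8 to 7: the hydrolysis is made deliberate. Aqueous oxalic acid in THF would convert 8 into the flavone-5,8-quinone F8. Na2S2O4 in aqueous THF under argon would reduce it to the 5,8-hydroquinone F9. Trimethylsilyldiazomethane in MeOH–toluene should methylate only the free, non-chelated 8-hydroxyl, returning 7 without base that could disturb the acetates.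

**Step 2.**
- What may go wrong: loss of a second acetate (at O4' or O3) during thiolysis, or incomplete cleavage at O7, giving mixtures of partially acylated flavonols.
- Fallback from 2 directly to 5: alkylative deacetylation with prenyl bromide, K2CO3 and KI in dry acetone at reflux. The most labile aryl acetate (O7) is cleaved in the flask and the phenoxide is alkylated at once, an established way of turning flavone 7-acetates into 7-ethers. No new compound is isolated, and step 3 is bypassed as well.

## Further compounds

F1 | step 4 | 3,7-bis(benzyloxy)-2-[4-(benzyloxy)-3-methoxyphenyl]-5-hydroxy-4H-chromen-4-one | COc1cc(-c2oc3cc(OCc4ccccc4)cc(O)c3c(=O)c2OCc2ccccc2)ccc1OCc1ccccc1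
F2 | step 4 | potassium 3,7-bis(benzyloxy)-2-[4-(benzyloxy)-3-methoxyphenyl]-5-hydroxy-4-oxo-4H-chromen-8-yl sulfate | COc1cc(-c2oc3c(OS(=O)(=O)[O-])c(OCc4ccccc4)cc(O)c3c(=O)c2OCc2ccccc2)ccc1OCc1ccccc1.[K+]
F3 | step 4 | 3,7-bis(benzyloxy)-2-[4-(benzyloxy)-3-methoxyphenyl]-5,8-dihydroxy-4H-chromen-4-one | COc1cc(-c2oc3c(O)c(OCc4ccccc4)cc(O)c3c(=O)c2OCc2ccccc2)ccc1OCc1ccccc1
F4 | step 4 | 3,7-bis(benzyloxy)-2-[4-(benzyloxy)-3-methoxyphenyl]-5-hydroxy-8-methoxy-4H-chromen-4-one | COc1cc(-c2oc3c(OC)c(OCc4ccccc4)cc(O)c3c(=O)c2OCc2ccccc2)ccc1OCc1ccccc1
F5 | step 4 | limocitrin, 3,5,7-trihydroxy-2-(4-hydroxy-3-methoxyphenyl)-8-methoxy-4H-chromen-4-one | COc1cc(-c2oc3c(OC)c(O)cc(O)c3c(=O)c2O)ccc1O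
F6 | step 4 | 2-[4-(acetyloxy)-3-methoxyphenyl]-5-hydroxy-8-methoxy-4-oxo-4H-chromene-3,7-diyl diacetate | COc1cc(-c2oc3c(OC)c(OC(C)=O)cc(O)c3c(=O)c2OC(C)=O)ccc1OC(C)=O
F7 | step 4 | 2-[4-(acetyloxy)-3-methoxyphenyl]-5,7-dihydroxy-8-methoxy-4-oxo-4H-chromen-3-yl acetate | COc1cc(-c2oc3c(OC)c(O)cc(O)c3c(=O)c2OC(C)=O)ccc1OC(C)=O
F8 | step 5 | 2-[4-(acetyloxy)-3-methoxyphenyl]-7-[(3-methylbut-2-en-1-yl)oxy]-4,5,8-trioxo-5,8-dihydro-4H-chromen-3-yl acetate | COc1cc(C2=C(OC(C)=O)C(=O)C3=C(O2)C(=O)C(OCC=C(C)C)=CC3=O)ccc1OC(C)=O
F9 | step 5 | 2-[4-(acetyloxy)-3-methoxyphenyl]-5,8-dihydroxy-7-[(3-methylbut-2-en-1-yl)oxy]-4-oxo-4H-chromen-3-yl acetate | COc1cc(-c2oc3c(O)c(OCC=C(C)C)cc(O)c3c(=O)c2OC(C)=O)ccc1OC(C)=O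
F0 | step 2 | none | none
A1 | alternative 1 | trans-5,7-bis(benzyloxy)-2-[4-(benzyloxy)-3-methoxyphenyl]-3-hydroxy-8-methoxychroman-4-one (racemic, one enantiomer drawn) | COc1cc([C@H]2Oc3c(OC)c(OCc4ccccc4)cc(OCc4ccccc4)c3C(=O)[C@@H]2O)ccc1OCc1ccccc1
A2 | alternative 1 | 4,6-bis(benzyloxy)-2-{1-[4-(benzyloxy)-3-methoxyphenyl]-2-oxoethoxy}-3-methoxybenzaldehyde (racemic) | COc1cc(C(C=O)Oc2c(OC)c(OCc3ccccc3)cc(OCc3ccccc3)c2C=O)ccc1OCc1ccccc1
A3 | alternative 2 | 2-(benzyloxy)-1-[4,6-bis(benzyloxy)-3-methoxy-2-(methoxymethoxy)phenyl]-3-[4-(benzyloxy)-3-methoxyphenyl]propane-1,3-dione (racemic, enolisable at C2) | COCOc1c(C(=O)C(OCc2ccccc2)C(=O)c2ccc(OCc3ccccc3)c(OC)c2)c(OCc2ccccc2)cc(OCc2ccccc2)c1OC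
A4 | alternative 2 | 1,5-bis(benzyloxy)-2-iodo-4-methoxy-3-(methoxymethoxy)benzene | COCOc1c(I)c(OCc2ccccc2)cc(OCc2ccccc2)c1OC
A5 | alternative 2 | 2-(benzyloxy)-1-[4-(benzyloxy)-3-methoxyphenyl]ethan-1-one | COc1cc(C(=O)COCc2ccccc2)ccc1OCc1ccccc1
A6 | alternative 2 | carbon monoxide | [C-]#[O+]
A7 | alternative 3 | 2-[4-(benzoyloxy)-3-methoxyphenyl]-5-hydroxy-8-methoxy-7-[(3-methylbut-2-en-1-yl)oxy]-4-oxo-4H-chromen-3-yl benzoate | COc1cc(-c2oc3c(OC)c(OCC=C(C)C)cc(O)c3c(=O)c2OC(=O)c2ccccc2)ccc1OC(=O)c1ccccc1
A8 | alternative 3 | 1-[4-(benzoyloxy)-3-methoxyphenyl]-3-{2-hydroxy-5-methoxy-4-[(3-methylbut-2-en-1-yl)oxy]phenyl}-1,3-dioxopropan-2-yl benzoate (racemic, enolisable) | COc1cc(C(=O)C(OC(=O)c2ccccc2)C(=O)c2cc(OC)c(OCC=C(C)C)cc2O)ccc1OC(=O)c1ccccc1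
A9 | alternative 3 | 1-[4-(benzoyloxy)-3-methoxyphenyl]-3-{3,3-dimethoxy-4-[(3-methylbut-2-en-1-yl)oxy]-6-oxocyclohexa-1,4-dien-1-yl}-1,3-dioxopropan-2-yl benzoate | COc1cc(C(=O)C(OC(=O)c2ccccc2)C(=O)C2=CC(OC)(OC)C(OCC=C(C)C)=CC2=O)ccc1OC(=O)c1ccccc1
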